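The route builds aromatic ring A last, onto an enantiopure ring C. The precursor is an (S)-2-aryl-2,3-dihydropyran-4-one carrying a diazoacetyl group on its C6, paired with a geranyl-substituted triisopropylsiloxyalkyne. Light triggers a Wolff shift. Ketene–alkyne [2+2] addition, four-electron opening and six-electron closure follow, so one operation makes C8–C8a, C5–C6, C7–C8 and C4a–C5. The feature exploited is the contiguous C5(OH)–C6(geranyl)–C7(O) array of pentasubstituted ring A. It maps onto the ketene carbonyl carbon, the nucleophilic alkyne carbon and the oxygen-bearing alkyne carbon, so geranyl cannot reach C8. C2 comes from a catalytic asymmetric aldol–cyclisation and afterwards meets only near-neutral reagents.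

Key step: step 7

Assumption: in step 2 the (S,S)-catalyst is taken to leave the Si face of the aldehyde open, and if a first run shows the opposite sense the mirror-image catalyst is used with no other change; in step 7 all ring atoms carry flavanone numbers (O1, C2, C3, C4, C4a, C5–C8, C8a).

Step 1
Reactants: 1 methyl 2,4-dioxopentanoate
Product: 2 methyl (2Z)-2,4-bis(trimethylsilyloxy)penta-2,4-dienoate
Conditions: Me3SiOTf (2.2 equiv), Et3N (2.5 equiv), Et2O, 0 °C to rt
Reagents that add atoms: trimethylsilyl triflate, C[Si](C)(C)OS(=O)(=O)C(F)(F)F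
Why: Soft enolisation with a silyl triflate and an amine, the standard entry to 1,3-bis(silyloxy)dienes from 1,3-dicarbonyl compounds, silylates the chelated C2 enol and then the acetyl methyl side, the only position still able to lose a proton, and the C2=C3 geometry does not matter because it vanishes in step 2.

Step 2
Reactants: 3 veratraldehyde (3,4-dimethoxybenzaldehyde); 2 methyl (2Z)-2,4-bis(trimethylsilyloxy)penta-2,4-dienoate
Product: 6 methyl (2S)-2-(3,4-dimethoxyphenyl)-4-oxo-3,4-dihydro-2H-pyran-6-carboxylate, via trichlorosilyl aldolate 4 (not isolated), via hydroxy diketo ester 5 (not isolated)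
Conditions: SiCl4 (1.5 equiv), (S,S)-bis(phosphoramide) (5 mol %; two cyclic P(=O) amides of N,N'-dimethyl-1,1'-binaphthyl-2,2'-diamine joined at P through MeN(CH2)5NMe), iPr2NEt (10 mol %), CH2Cl2, −78 °C; sat. aq NaHCO3; crude, TFA, CH2Cl2, 0 °C
Reagents that add atoms: none
Why: This is a catalytic asymmetric Mukaiyama aldol addition followed by acid cyclodehydration, a stepwise formal hetero-Diels–Alder reaction, in which the phosphoramide-bound chlorosilyl cation is Lewis-acidic enough for an electron-rich aryl aldehyde and an ester-weakened diene, the terminal CH2 (fed by both oxygen donors) attacks the Si face left open by the binaphthyl walls to set C2 as S, and TFA closes O1–C6 through the hemiketal without breaking the benzylic C2–O bond.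

Step 3
Reactants: 6 methyl (2S)-2-(3,4-dimethoxyphenyl)-4-oxo-3,4-dihydro-2H-pyran-6-carboxylate
Product: 7 (2S)-2-(3,4-dimethoxyphenyl)-4-oxo-3,4-dihydro-2H-pyran-6-carboxylic acid
Conditions: Me3SnOH (4 equiv), 1,2-dichloroethane, 60 °C; cold 1 M aq HCl wash
Reagents that add atoms: trimethyltin hydroxide, C[Sn](C)(C)O
Why: Trimethyltin hydroxide hydrolysis of a methyl ester runs close to neutrality by tin-assisted acyl substitution, which avoids the hydroxide-induced E1cB opening of ring C (C3 deprotonation, then loss of the vinylogous carboxylate from C2) and so protects the C2 configuration.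

Step 4
Reactants: 7 (2S)-2-(3,4-dimethoxyphenyl)-4-oxo-3,4-dihydro-2H-pyran-6-carboxylic acid
Product: 9 (S)-6-(diazoacetyl)-2-(3,4-dimethoxyphenyl)-2,3-dihydro-4H-pyran-4-one, via acid chloride 8 (not isolated)
Conditions: Me2C=C(Cl)NMe2 (1.1 equiv), CH2Cl2, 0 °C; then Me3SiCHN2 (2 equiv), THF/MeCN, 0 °C
Reagents that add atoms: trimethylsilyldiazomethane, C[Si](C)(C)C=[N+]=[N-]
Why: Neutral acid chloride formation with the α-chloroenamine and C-acylation of the silylated diazoalkane (acylation stage of the Arndt–Eistert sequence, silicon leaving as Me3SiCl) need no amine base, and the bulky reagent is preferred to diazomethane because it is much slower in 1,3-dipolar cycloaddition to the doubly activated ring double bond.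

Step 5
Reactants: 10 geranyl bromide ((E)-1-bromo-3,7-dimethylocta-2,6-diene)
Product: 11 (E)-5,9-dimethyldeca-4,8-dien-1-yne
Conditions: HC≡CMgBr (2.5 equiv), CuI (10 mol %), THF, 0 °C to rt
Reagents that add atoms: ethynylmagnesium bromide, C#C[Mg]Br
Why: Copper-catalysed SN2 coupling of an alkynyl Grignard reagent with a primary allylic bromide joins the partners at the unhindered terminus with the E-alkene retained, and the excess of reagent suppresses double alkylation of acetylene.

Step 6
Reactants: 11 (E)-5,9-dimethyldeca-4,8-dien-1-yne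
Product: 14 [(E)-5,9-dimethyldeca-4,8-dien-1-yn-1-yl]oxy(triisopropyl)silane, via lithium acetylide 12 (not isolated), via lithium ynolate 13 (not isolated)
Conditions: n-BuLi (1.0 equiv), THF, −78 °C; t-BuOOLi (from t-BuOOH + LiN(SiMe3)2), −78 to 0 °C; iPr3SiOTf, −78 to 0 °C
Reagents that add atoms: tert-butyl hydroperoxide, CC(C)(C)OO; triisopropylsilyl triflate, CC(C)[Si](C(C)C)(C(C)C)OS(=O)(=O)C(F)(F)F
Why: Oxidation of a lithium acetylide by lithium tert-butyl peroxide (attack of the acetylide carbon on the O–O bond) gives the ynolate, which the hard and bulky silyl triflate traps on oxygen as the silyl ynol ether, while the isolated trisubstituted alkenes are inert to this nucleophilic oxidant.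

Step 7
Reactants: 9 (S)-6-(diazoacetyl)-2-(3,4-dimethoxyphenyl)-2,3-dihydro-4H-pyran-4-one; 14 [(E)-5,9-dimethyldeca-4,8-dien-1-yn-1-yl]oxy(triisopropyl)silane
Product: 18 (S)-6-geranyl-5-hydroxy-3',4'-dimethoxy-7-(triisopropylsilyloxy)flavanone, via vinylketene 15 (not isolated), via vinylcyclobutenone 16 (not isolated), via dienylketene 17 (not isolated)
Conditions: 14 (1.3 equiv), degassed CH2Cl2, LED 385–405 nm, 20 °C; then solvent switch to toluene, 100 °C, dark
Reagents that add atoms: none
Why: Light at the long-wave edge of the diazoketone band, where the ring C enone and the veratryl group are transparent, expels N2 and C8a shifts to the carbene carbon (Wolff rearrangement, C8–C8a) to give vinylketene 15, whose carbonyl carbon is the future C5. The polarised ynol ether 14 adds across the ketene C=C in a [2+2] cycloaddition, its nucleophilic geranyl-bearing carbon binding the ketene carbonyl carbon (C5–C6) and its oxygenated carbon binding C8 (C7–C8), which gives vinylcyclobutenone 16. On heating in the dark, 16 opens by conrotatory four-electron cleavage of C5–C8 to dienylketene 17, and ring A, the only ring formed, closes by disrotatory six-electron electrocyclisation between C5 and C4a, after which the dienone enolises at once because its C4a–H sits between two carbonyl groups. The closest known reaction type is the diazoketone variant of the Danheiser benzannulation, established for acyclic, carbocyclic and heteroaromatic unsaturated diazoketones with triisopropylsiloxyalkynes; an enone-bearing oxygen heterocycle as ketene carrier is the untried element. No lasting stereocentre is created (the sp3 carbon C8 of 16 becomes planar again) and C2 is a spectator under these neutral conditions. The selectivity needed is the orientation of the alkyne, secured by oxygen-donor polarisation of 14, while the ketene arm lies trans to C4 across C4a=C8a, so that closure onto the C4 carbonyl oxygen to a 2-pyranone is geometrically impossible and only H points into the cyclising terminus.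

Step 8
Reactants: 18 (S)-6-geranyl-5-hydroxy-3',4'-dimethoxy-7-(triisopropylsilyloxy)flavanone
Product: 19 (S)-6-geranyl-5,7-dihydroxy-3',4'-dimethoxyflavanone (target, CNP0268555.1)
Conditions: Bu4NF (1.1 equiv), AcOH (1.3 equiv), THF, 0 °C
Reagents that add atoms: none
Why: Fluoride cleavage of a phenolic silyl ether is fast at 0 °C, and the acetic acid buffer keeps the medium too weakly basic for retro-oxa-Michael opening at C2 (racemisation) and too weakly acidic for chroman formation between the geranyl chain and its flanking phenols.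

Compound list
1 | methyl 2,4-dioxopentanoate | CC(=O)CC(=O)C(=O)OC | starting material
2 | methyl (2Z)-2,4-bis(trimethylsilyloxy)penta-2,4-dienoate | COC(=O)/C(O[Si](C)(C)C)=C/C(=C)O[Si](C)(C)C | intermediate
3 | veratraldehyde | COc1ccc(C=O)cc1OC | starting material
4 | methyl (2Z,6S)-6-(3,4-dimethoxyphenyl)-4-oxo-6-(trichlorosilyloxy)-2-(trimethylsilyloxy)hex-2-enoate | COc1ccc([C@@H](O[Si](Cl)(Cl)Cl)CC(=O)/C=C(\O[Si](C)(C)C)C(=O)OC)cc1OC | intermediate
5 | methyl (6S)-6-(3,4-dimethoxyphenyl)-6-hydroxy-2,4-dioxohexanoate (in equilibrium with its enol and cyclic hemiketal) | COc1ccc([C@@H](O)CC(=O)CC(=O)C(=O)OC)cc1OC | intermediate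
6 | methyl (2S)-2-(3,4-dimethoxyphenyl)-4-oxo-3,4-dihydro-2H-pyran-6-carboxylate | COc1ccc([C@@H]2CC(=O)C=C(C(=O)OC)O2)cc1OC | intermediate
7 | (2S)-2-(3,4-dimethoxyphenyl)-4-oxo-3,4-dihydro-2H-pyran-6-carboxylic acid | COc1ccc([C@@H]2CC(=O)C=C(C(=O)O)O2)cc1OC | intermediate
8 | (2S)-2-(3,4-dimethoxyphenyl)-4-oxo-3,4-dihydro-2H-pyran-6-carbonyl chloride | COc1ccc([C@@H]2CC(=O)C=C(C(=O)Cl)O2)cc1OC | intermediate
9 | (S)-6-(diazoacetyl)-2-(3,4-dimethoxyphenyl)-2,3-dihydro-4H-pyran-4-one | COc1ccc([C@@H]2CC(=O)C=C(C(=O)C=[N+]=[N-])O2)cc1OC | intermediate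
10 | geranyl bromide | CC(C)=CCC/C(C)=C/CBr | starting material
11 | (E)-5,9-dimethyldeca-4,8-dien-1-yne | CC(C)=CCC/C(C)=C/CC#C | intermediate
12 | lithium acetylide of 11 | CC(C)=CCC/C(C)=C/CC#C[Li] | intermediate
13 | lithium (E)-5,9-dimethyldeca-4,8-dien-1-yn-1-olate | CC(C)=CCC/C(C)=C/CC#CO[Li] | intermediate
14 | [(E)-5,9-dimethyldeca-4,8-dien-1-yn-1-yl]oxy(triisopropyl)silane | CC(C)=CCC/C(C)=C/CC#CO[Si](C(C)C)(C(C)C)C(C)C | intermediate
15 | (S)-2-(3,4-dimethoxyphenyl)-6-(2-oxoethenyl)-2,3-dihydro-4H-pyran-4-one | COc1ccc([C@@H]2CC(=O)C=C(C=C=O)O2)cc1OC | intermediate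
16 | 4-[(2S)-2-(3,4-dimethoxyphenyl)-4-oxo-3,4-dihydro-2H-pyran-6-yl]-2-geranyl-3-(triisopropylsilyloxy)cyclobut-2-en-1-one (both epimers at the sp3 ring carbon) | COc1ccc([C@@H]2CC(=O)C=C(C3C(=O)C(C/C=C(\C)CCC=C(C)C)=C3O[Si](C(C)C)(C(C)C)C(C)C)O2)cc1OC | intermediate
17 | 4-[(2S)-2-(3,4-dimethoxyphenyl)-4-oxo-3,4-dihydro-2H-pyran-6-yl]-2-geranyl-3-(triisopropylsilyloxy)buta-1,3-dien-1-one, C6 and C8a cis across C7=C8 | COc1ccc([C@@H]2CC(=O)C=C(/C=C(O[Si](C(C)C)(C(C)C)C(C)C)\C(=C=O)C/C=C(\C)CCC=C(C)C)O2)cc1OC | intermediate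
18 | (S)-6-geranyl-5-hydroxy-3',4'-dimethoxy-7-(triisopropylsilyloxy)flavanone | COc1ccc([C@@H]2CC(=O)c3c(cc(O[Si](C(C)C)(C(C)C)C(C)C)c(C/C=C(\C)CCC=C(C)C)c3O)O2)cc1OC | intermediate
19 | (S)-6-geranyl-5,7-dihydroxy-3',4'-dimethoxyflavanone | COc1ccc([C@@H]2CC(=O)c3c(cc(O)c(C/C=C(\C)CCC=C(C)C)c3O)O2)cc1OC | target

Total step count: 8 (fragment 1: steps 1–4; fragment 2: steps 5–6; union and deprotection: steps 7–8).
Longest linear sequence: 6 steps (1, 2, 3, 4, 7, 8).

Steps most likely to fail

1. Step 7.
- Residual absorption by the enone could lead to photocycloaddition with the geranyl alkenes or to photochemical opening of ring C.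
- The electron-poor ketene could be lost by dimerisation or hydration faster than the alkyne captures it.
- The thermal cascade could stall at the cyclobutenone stage.
- The fallback buys ring A instead of building it and uses known chalcone chemistry. It sets out from 10 and 3 and rejoins the route at 19.
- C-alkylation of commercial 2,4,6-trihydroxyacetophenone with 10 (K2CO3, acetone) should give 3-geranyl-2,4,6-trihydroxyacetophenone F1.
- MOMCl/iPr2NEt caps the 4- and 6-hydroxyls to give 3-geranyl-2-hydroxy-4,6-bis(methoxymethoxy)acetophenone F2.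
- Claisen–Schmidt condensation with 3 (KOH, EtOH) gives the protected chalcone F3, and HCl/MeOH frees the trihydroxychalcone F4.
- NaOAc in refluxing EtOH closes ring C by oxa-Michael addition to the racemic 6-geranylflavanone F5 together with the racemic 8-geranyl isomer F6.
- Chromatography separates the two isomers, and preparative HPLC of F5 on a polysaccharide chiral phase delivers 19.

2. Step 2.
- The ester-weakened diene may add sluggishly to the electron-rich aldehyde, or the facial selectivity may be poor.
- Acid-induced loss of water from the benzylic carbinol before ring closure would erode the enantiomeric purity through reclosure of an achiral dienone.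
- The fallback sets C2 by reagent-controlled methallylboration and builds the dicarbonyl chain afterwards. It sets out from 3 and rejoins the route at 5.
- B-methallyldiisopinocampheylborane, made from (−)-B-methoxydiisopinocampheylborane and methallylmagnesium chloride, adds to 3 at −78 °C to give (S)-1-(3,4-dimethoxyphenyl)-3-methylbut-3-en-1-ol F7.
- TBSCl/imidazole gives the silyl ether F8.
- Lemieux–Johnson cleavage (OsO4 cat., NaIO4, 2,6-lutidine) gives (S)-4-(tert-butyldimethylsilyloxy)-4-(3,4-dimethoxyphenyl)butan-2-one F9.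
- Kinetic enolisation with LiN(SiMe3)2 and Claisen condensation with dimethyl oxalate give the silylated diketo ester F10.
- Bu4NF/AcOH releases 5, which is cyclised with TFA as in step 2.

3. Step 4.
- The diazoalkane may add as a 1,3-dipole to the ring double bond in competition with acylation.
- The diazoketone may be captured by chloride sources to give a chloromethyl ketone.
- The fallback replaces diazoalkane acylation by diazo group transfer. It sets out from 8 and rejoins the route at 9.
- Negishi-type acylation of MeZnCl with 8 (Pd(PPh3)4 cat., THF, 0 °C) gives (S)-6-acetyl-2-(3,4-dimethoxyphenyl)-2,3-dihydro-4H-pyran-4-one F11.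
- Deprotonation of the more accessible and more acidic acetyl methyl group (LiN(SiMe3)2, −78 °C) and trapping with CF3CO2CH2CF3 give the trifluoroacetyl diketone F12.
- Detrifluoroacetylative diazo transfer (MsN3, Et3N, H2O, MeCN, short contact) then gives 9.

Further compounds
F1 | step 7 | 3-geranyl-2,4,6-trihydroxyacetophenone | CC(=O)c1c(O)cc(O)c(C/C=C(\C)CCC=C(C)C)c1O
F2 | step 7 | 3-geranyl-2-hydroxy-4,6-bis(methoxymethoxy)acetophenone | CC(=O)c1c(OCOC)cc(OCOC)c(C/C=C(\C)CCC=C(C)C)c1O
F3 | step 7 | (E)-3'-geranyl-2'-hydroxy-3,4-dimethoxy-4',6'-bis(methoxymethoxy)chalcone | COCOc1cc(OCOC)c(C(=O)/C=C/c2ccc(OC)c(OC)c2)c(O)c1C/C=C(\C)CCC=C(C)C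
F4 | step 7 | (E)-3'-geranyl-2',4',6'-trihydroxy-3,4-dimethoxychalcone | Oc1cc(O)c(C(=O)/C=C/c2ccc(OC)c(OC)c2)c(O)c1C/C=C(\C)CCC=C(C)C
F5 | step 7 | racemic 6-geranyl-5,7-dihydroxy-3',4'-dimethoxyflavanone | COc1ccc(C2CC(=O)c3c(cc(O)c(C/C=C(\C)CCC=C(C)C)c3O)O2)cc1OC
F6 | step 7 | racemic 8-geranyl-5,7-dihydroxy-3',4'-dimethoxyflavanone | COc1ccc(C2CC(=O)c3c(O)cc(O)c(C/C=C(\C)CCC=C(C)C)c3O2)cc1OC
F7 | step 2 | (S)-1-(3,4-dimethoxyphenyl)-3-methylbut-3-en-1-ol | COc1ccc([C@@H](O)CC(C)=C)cc1OC
F8 | step 2 | (S)-tert-butyl{[1-(3,4-dimethoxyphenyl)-3-methylbut-3-en-1-yl]oxy}dimethylsilane | COc1ccc([C@@H](O[Si](C)(C)C(C)(C)C)CC(C)=C)cc1OC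
F9 | step 2 | (S)-4-(tert-butyldimethylsilyloxy)-4-(3,4-dimethoxyphenyl)butan-2-one | COc1ccc([C@@H](O[Si](C)(C)C(C)(C)C)CC(C)=O)cc1OC
F10 | step 2 | methyl (6S)-6-(tert-butyldimethylsilyloxy)-6-(3,4-dimethoxyphenyl)-2,4-dioxohexanoate | COc1ccc([C@@H](O[Si](C)(C)C(C)(C)C)CC(=O)CC(=O)C(=O)OC)cc1OC
F11 | step 4 | (S)-6-acetyl-2-(3,4-dimethoxyphenyl)-2,3-dihydro-4H-pyran-4-one | COc1ccc([C@@H]2CC(=O)C=C(C(C)=O)O2)cc1OC
F12 | step 4 | (S)-1-[2-(3,4-dimethoxyphenyl)-4-oxo-3,4-dihydro-2H-pyran-6-yl]-4,4,4-trifluorobutane-1,3-dione | COc1ccc([C@@H]2CC(=O)C=C(C(=O)CC(=O)C(F)(F)F)O2)cc1OC
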